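## Retrosynthetic overview

1. The ring ketone on the quaternary carbon and the C=O of the 3-oxobutyl arm are rejoined as a tetrasubstituted C=C (ozonolysis retron); the target's cyclohexane (ring A) then becomes one half of a cis-fused octalin whose temporary ring B holds both ring stereocenters.
2. Enabling feature: in ring A the C(CH3)2 carbon lies between the ring CH and a ring CH2, so CH–C(CH3)2–CH2 is a hydro-alkylated isopropenyl group; ring B carrying it is (R)-carvone (its C-5 = ring CH, C-6 = quaternary C–CH3, C-1/C-2 = the two ketone carbons, C-2 methyl = the acetyl CH3).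
3. Ring A is closed between the gem-dimethyl carbon and its ring CH2 neighbour by intramolecular reductive Markovnikov hydroalkylation (isopropenyl + primary C–I, two electrophilic carbons joined via a radical and nickel); precursor 9 comes from carvone by two α'-alkylations (arm first, then CH3 anti to isopropenyl) and halide exchange.
4. Side chain: Negishi coupling of enol triflate 13 with a five-carbon zinc reagent from methyl hydrogen (R)-3-methylglutarate; glyceride: (S)-solketal ester, acetal cleavage, primary acetylation.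
5. Ring order: ring B bought (carvone) → ring A closed (step 4) → ring B opened (step 13).

Key step: step 4

Remark: compounds 1, 2, 14 and 22 are taken as commercial; the descriptor change 5R (1, 4) → 5S (7, 9) → 4aS (10) reflects CIP priorities only, as this carbon is never touched.

## Route

Step 1
Reactants: 1 (R)-carvone; 2 1-chloro-3-iodopropane
Product: 4 (5R,6RS)-6-(3-chloropropyl)-2-methyl-5-(prop-1-en-2-yl)cyclohex-2-en-1-one, via lithium dienolate 3 (not isolated)
Conditions: LiN(i-Pr)2, THF, −78 °C; then 2, DMPU, −78 → −20 °C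
Reagents that add atoms: 1-chloro-3-iodopropane, ClCCCI
Why: Kinetic α'-deprotonation of the cross-conjugated enone and enolate alkylation (SN2) at the iodide end of the dihalide should install the three-carbon arm at C-6; the C-6 configuration is irrelevant because step 2 erases it.

Step 2
Reactants: 4 (5R,6RS)-6-(3-chloropropyl)-2-methyl-5-(prop-1-en-2-yl)cyclohex-2-en-1-one; 5 iodomethane
Product: 7 (5S,6R)-6-(3-chloropropyl)-2,6-dimethyl-5-(prop-1-en-2-yl)cyclohex-2-en-1-one, via lithium enolate 6 (not isolated)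
Conditions: LiN(i-Pr)2, THF, −78 °C; then MeI, −78 → 0 °C
Reagents that add atoms: iodomethane, CI
Why: Enolate alkylation in which the planar enolate 6 funnels both C-6 epimers of 4 into one product and iodomethane should attack the face anti to the adjacent isopropenyl group (1,2-induction), so that CH3 ends up trans and the chloropropyl arm cis to isopropenyl at the new quaternary stereocenter.

Step 3
Reactants: 7 (5S,6R)-6-(3-chloropropyl)-2,6-dimethyl-5-(prop-1-en-2-yl)cyclohex-2-en-1-one; 8 sodium iodide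
Product: 9 (5S,6R)-6-(3-iodopropyl)-2,6-dimethyl-5-(prop-1-en-2-yl)cyclohex-2-en-1-one
Conditions: NaI, acetone, reflux
Reagents that add atoms: sodium iodide, [Na+].[I-]
Why: Finkelstein halide exchange (SN2 at the unhindered primary chloride) driven by precipitation of NaCl; no stereocenter is touched.

Step 4
Reactants: 9 (5S,6R)-6-(3-iodopropyl)-2,6-dimethyl-5-(prop-1-en-2-yl)cyclohex-2-en-1-one
Product: 10 (4aS,8aR)-2,5,5,8a-tetramethyl-4a,5,6,7,8,8a-hexahydronaphthalen-1(4H)-one
Conditions: Mn(dpm)3 (dpm = 2,2,6,6-tetramethylheptane-3,5-dionate, 20 mol%), Ni(acac)2 (5 mol%), PhSiH3 (syringe pump), K2CO3, (CF3)2CHOH, ClCH2CH2Cl/propylene carbonate, 25 °C, 0.01 M, Ar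
Reagents that add atoms: none
Why: Proposed new method: a trivalent manganese hydride formed from Mn(dpm)3 and PhSiH3 should transfer a hydrogen atom to the CH2 terminus of the isopropenyl group and give the tertiary radical at the future gem-dimethyl carbon, while low-valent nickel activates the primary C–I bond; capture of the radical by the alkylnickel species and reductive elimination from nickel join the tertiary carbon to the terminal CH2 of the arm. The closest known reaction type is the intermolecular manganese/nickel dual-catalytic Markovnikov hydroalkylation of 1,1-disubstituted alkenes with primary alkyl iodides, which builds quaternary carbons; it is used here intramolecularly. Ring A closes in a formal 6-exo-tet mode (reductive elimination from a seven-membered nickelacycle), which is geometrically easy because the arm on C-6 and the isopropenyl group on C-5 are cis on ring B. No stereocenter is created: the new quaternary carbon bears two methyl groups, and the cis ring fusion (4aS,8aR) is inherited from steps 1 and 2. The step needs hydrogen atom transfer to the electron-rich 1,1-disubstituted alkene and not to the enone, which the known preference of such hydride catalysts for the isopropenyl group of carvone-type dienones should secure, and ring closure instead of plain reduction of radical or iodide, which high dilution and slow silane addition favour. Attack of the tertiary radical on the enone is ruled out by the substrate, since it would form a four-membered ring (β-carbon) or a strained 5-endo bicycle (α-carbon).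

Step 5
Reactants: 10 (4aS,8aR)-2,5,5,8a-tetramethyl-4a,5,6,7,8,8a-hexahydronaphthalen-1(4H)-one; 11 N-phenylbis(trifluoromethanesulfonimide)
Product: 13 (4aS,8aR)-2,5,5,8a-tetramethyl-3,4,4a,5,6,7,8,8a-octahydronaphthalen-1-yl trifluoromethanesulfonate, via lithium enolate 12 (not isolated)
Conditions: LiBH(s-Bu)3, THF, −78 °C; then PhNTf2, −78 °C → rt
Reagents that add atoms: N-phenylbis(trifluoromethanesulfonimide), FC(F)(F)S(=O)(=O)N(c1ccccc1)S(=O)(=O)C(F)(F)F
Why: Conjugate hydride reduction of the β-unsubstituted, carbonyl-hindered enone followed by O-sulfonylation of the regiodefined enolate (reductive enolate trapping) should give the tetrasubstituted enol triflate, the quaternary C-8a excluding any other enolate; no stereocenter is formed.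

Step 6
Reactants: 14 (3R)-5-methoxy-3-methyl-5-oxopentanoic acid (methyl hydrogen (R)-3-methylglutarate)
Product: 15 methyl (3R)-5-hydroxy-3-methylpentanoate
Conditions: BH3·SMe2, THF, −10 °C → rt; MeOH quench
Reagents that add atoms: none
Why: Chemoselective borane reduction of a carboxylic acid in the presence of a methyl ester; the stereocenter is not involved.

Step 7
Reactants: 15 methyl (3R)-5-hydroxy-3-methylpentanoate; 16 iodine
Product: 17 methyl (3S)-5-iodo-3-methylpentanoate
Conditions: I2, PPh3, imidazole, CH2Cl2, 0 °C → rt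
Reagents that add atoms: iodine, II
Why: Appel-type iodination of the primary alcohol (alkoxyphosphonium, SN2 by iodide) under neutral conditions that should keep the hydroxy ester from lactonising; the descriptor changes by CIP priority only.

Step 8
Reactants: 13 (4aS,8aR)-2,5,5,8a-tetramethyl-3,4,4a,5,6,7,8,8a-octahydronaphthalen-1-yl trifluoromethanesulfonate; 17 methyl (3S)-5-iodo-3-methylpentanoate
Product: 19 methyl (3R)-3-methyl-5-[(4aS,8aR)-2,5,5,8a-tetramethyl-3,4,4a,5,6,7,8,8a-octahydronaphthalen-1-yl]pentanoate, via alkylzinc iodide 18 (not isolated)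
Conditions: Zn dust (activated: BrCH2CH2Br, Me3SiCl), LiCl, THF, 40 °C; then 13, PdCl2(dppf) (dppf = 1,1'-bis(diphenylphosphino)ferrocene, 5 mol%), THF/NMP, 60 °C
Reagents that add atoms: methyl (3S)-5-iodo-3-methylpentanoate (17), ICC[C@@H](C)CC(=O)OC
Why: Negishi cross-coupling in which ester-tolerant zinc insertion gives the primary alkylzinc, and zerovalent palladium adds to the enol triflate, transmetalates and reductively eliminates (the wide-bite-angle ligand disfavouring β-hydride elimination), as precedented for 2,6,6-trimethylcyclohexenyl triflates; no stereocenter is formed.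

Step 9
Reactants: 19 methyl (3R)-3-methyl-5-[(4aS,8aR)-2,5,5,8a-tetramethyl-3,4,4a,5,6,7,8,8a-octahydronaphthalen-1-yl]pentanoate; 20 lithium hydroxide
Product: 21 (3R)-3-methyl-5-[(4aS,8aR)-2,5,5,8a-tetramethyl-3,4,4a,5,6,7,8,8a-octahydronaphthalen-1-yl]pentanoic acid
Conditions: LiOH·H2O, THF/MeOH/H2O, rt; then 1 M HCl
Reagents that add atoms: lithium hydroxide, [Li+].[OH-]
Why: Saponification of the methyl ester while the diketone is still masked as the alkene, so that no aldol chemistry can interfere and no stereocenter is at risk.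

Step 10
Reactants: 21 (3R)-3-methyl-5-[(4aS,8aR)-2,5,5,8a-tetramethyl-3,4,4a,5,6,7,8,8a-octahydronaphthalen-1-yl]pentanoic acid; 22 (S)-solketal, [(4S)-2,2-dimethyl-1,3-dioxolan-4-yl]methanol
Product: 23 [(4R)-2,2-dimethyl-1,3-dioxolan-4-yl]methyl (3R)-3-methyl-5-[(4aS,8aR)-2,5,5,8a-tetramethyl-3,4,4a,5,6,7,8,8a-octahydronaphthalen-1-yl]pentanoate
Conditions: DCC, DMAP (cat.), CH2Cl2, 0 °C → rt
Reagents that add atoms: (S)-solketal, OC[C@H]1COC(C)(C)O1
Why: Steglich esterification of the acid with the primary alcohol of the chiral-pool glycerol acetonide, which brings in the glycerol stereocenter untouched (descriptor change by CIP priority only).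

Step 11
Reactants: 23 [(4R)-2,2-dimethyl-1,3-dioxolan-4-yl]methyl (3R)-3-methyl-5-[(4aS,8aR)-2,5,5,8a-tetramethyl-3,4,4a,5,6,7,8,8a-octahydronaphthalen-1-yl]pentanoate
Product: 24 (2R)-2,3-dihydroxypropyl (3R)-3-methyl-5-[(4aS,8aR)-2,5,5,8a-tetramethyl-3,4,4a,5,6,7,8,8a-octahydronaphthalen-1-yl]pentanoate
Conditions: AcOH/H2O (4:1), 40 °C
Reagents that add atoms: none
Why: Mild acid-catalysed hydrolysis of the isopropylidene acetal, chosen so that neither 1→2 acyl migration nor isomerisation of the already most-substituted alkene should occur.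

Step 12
Reactants: 24 (2R)-2,3-dihydroxypropyl (3R)-3-methyl-5-[(4aS,8aR)-2,5,5,8a-tetramethyl-3,4,4a,5,6,7,8,8a-octahydronaphthalen-1-yl]pentanoate; 25 acetyl chloride
Product: 26 (2R)-3-(acetyloxy)-2-hydroxypropyl (3R)-3-methyl-5-[(4aS,8aR)-2,5,5,8a-tetramethyl-3,4,4a,5,6,7,8,8a-octahydronaphthalen-1-yl]pentanoate
Conditions: AcCl, 2,4,6-collidine, CH2Cl2, −78 °C
Reagents that add atoms: acetyl chloride, CC(Cl)=O
Why: Kinetically controlled site-selective acylation of the primary over the secondary hydroxyl with an acyl chloride and a hindered pyridine base at low temperature, leaving the carbinol stereocenter untouched.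

Step 13
Reactants: 26 (2R)-3-(acetyloxy)-2-hydroxypropyl (3R)-3-methyl-5-[(4aS,8aR)-2,5,5,8a-tetramethyl-3,4,4a,5,6,7,8,8a-octahydronaphthalen-1-yl]pentanoate; 27 ozone
Product: 29 (2R)-3-(acetyloxy)-2-hydroxypropyl (3R)-3-methyl-6-oxo-6-[(1R,2S)-1,3,3-trimethyl-2-(3-oxobutyl)cyclohexyl]hexanoate, via ozonide 28 (not isolated)
Conditions: O3, CH2Cl2, −78 °C; then PPh3, −78 °C → rt
Reagents that add atoms: ozone, [O-][O+]=O
Why: Criegee ozonolysis of the electron-rich tetrasubstituted alkene, whose tethered ketone and carbonyl oxide close to ozonide 28 that PPh3 reduces to the two ketones; esters and the free hydroxyl are inert to ozone, and neither ring stereocenter is enolisable (one is quaternary, the other β to the ketone).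

## Compound list

1 | (R)-carvone, (5R)-2-methyl-5-(prop-1-en-2-yl)cyclohex-2-en-1-one | CC1=CC[C@@H](C(C)=C)CC1=O | starting material
2 | 1-chloro-3-iodopropane | ClCCCI | starting material
3 | lithium (3R)-6-methyl-3-(prop-1-en-2-yl)cyclohexa-1,5-dien-1-olate | [Li+].CC1=CC[C@@H](C(C)=C)C=C1[O-] | intermediate
4 | (5R,6RS)-6-(3-chloropropyl)-2-methyl-5-(prop-1-en-2-yl)cyclohex-2-en-1-one (C-6 epimers) | CC1=CC[C@@H](C(C)=C)C(CCCCl)C1=O | intermediate
5 | iodomethane | CI | starting material
6 | lithium (3S)-2-(3-chloropropyl)-6-methyl-3-(prop-1-en-2-yl)cyclohexa-1,5-dien-1-olate | [Li+].CC1=CC[C@@H](C(C)=C)C(CCCCl)=C1[O-] | intermediate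
7 | (5S,6R)-6-(3-chloropropyl)-2,6-dimethyl-5-(prop-1-en-2-yl)cyclohex-2-en-1-one (arm cis to isopropenyl) | CC1=CC[C@@H](C(C)=C)[C@@](C)(CCCCl)C1=O | intermediate
8 | sodium iodide | [Na+].[I-] | starting material
9 | (5S,6R)-6-(3-iodopropyl)-2,6-dimethyl-5-(prop-1-en-2-yl)cyclohex-2-en-1-one | CC1=CC[C@@H](C(C)=C)[C@@](C)(CCCI)C1=O | intermediate
10 | (4aS,8aR)-2,5,5,8a-tetramethyl-4a,5,6,7,8,8a-hexahydronaphthalen-1(4H)-one (cis-fused) | CC1=CC[C@H]2C(C)(C)CCC[C@@]2(C)C1=O | intermediate
11 | N-phenylbis(trifluoromethanesulfonimide) | FC(F)(F)S(=O)(=O)N(c1ccccc1)S(=O)(=O)C(F)(F)F | starting material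
12 | lithium (4aS,8aR)-2,5,5,8a-tetramethyl-3,4,4a,5,6,7,8,8a-octahydronaphthalen-1-olate | [Li+].CC1=C([O-])[C@]2(C)CCCC(C)(C)[C@@H]2CC1 | intermediate
13 | (4aS,8aR)-2,5,5,8a-tetramethyl-3,4,4a,5,6,7,8,8a-octahydronaphthalen-1-yl trifluoromethanesulfonate | CC1=C(OS(=O)(=O)C(F)(F)F)[C@]2(C)CCCC(C)(C)[C@@H]2CC1 | intermediate
14 | (3R)-5-methoxy-3-methyl-5-oxopentanoic acid | OC(=O)C[C@@H](C)CC(=O)OC | starting material
15 | methyl (3R)-5-hydroxy-3-methylpentanoate | OCC[C@@H](C)CC(=O)OC | intermediate
16 | iodine | II | starting material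
17 | methyl (3S)-5-iodo-3-methylpentanoate | ICC[C@@H](C)CC(=O)OC | intermediate
18 | iodo[(3S)-5-methoxy-3-methyl-5-oxopentyl]zinc | I[Zn]CC[C@@H](C)CC(=O)OC | intermediate
19 | methyl (3R)-3-methyl-5-[(4aS,8aR)-2,5,5,8a-tetramethyl-3,4,4a,5,6,7,8,8a-octahydronaphthalen-1-yl]pentanoate | CC1=C(CC[C@@H](C)CC(=O)OC)[C@]2(C)CCCC(C)(C)[C@@H]2CC1 | intermediate
20 | lithium hydroxide | [Li+].[OH-] | starting material
21 | (3R)-3-methyl-5-[(4aS,8aR)-2,5,5,8a-tetramethyl-3,4,4a,5,6,7,8,8a-octahydronaphthalen-1-yl]pentanoic acid | CC1=C(CC[C@@H](C)CC(=O)O)[C@]2(C)CCCC(C)(C)[C@@H]2CC1 | intermediate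
22 | (S)-solketal, [(4S)-2,2-dimethyl-1,3-dioxolan-4-yl]methanol | OC[C@H]1COC(C)(C)O1 | starting material
23 | [(4R)-2,2-dimethyl-1,3-dioxolan-4-yl]methyl (3R)-3-methyl-5-[(4aS,8aR)-2,5,5,8a-tetramethyl-3,4,4a,5,6,7,8,8a-octahydronaphthalen-1-yl]pentanoate | CC1=C(CC[C@@H](C)CC(=O)OC[C@H]3COC(C)(C)O3)[C@]2(C)CCCC(C)(C)[C@@H]2CC1 | intermediate
24 | (2R)-2,3-dihydroxypropyl (3R)-3-methyl-5-[(4aS,8aR)-2,5,5,8a-tetramethyl-3,4,4a,5,6,7,8,8a-octahydronaphthalen-1-yl]pentanoate | CC1=C(CC[C@@H](C)CC(=O)OC[C@H](O)CO)[C@]2(C)CCCC(C)(C)[C@@H]2CC1 | intermediate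
25 | acetyl chloride | CC(Cl)=O | starting material
26 | (2R)-3-(acetyloxy)-2-hydroxypropyl (3R)-3-methyl-5-[(4aS,8aR)-2,5,5,8a-tetramethyl-3,4,4a,5,6,7,8,8a-octahydronaphthalen-1-yl]pentanoate | CC1=C(CC[C@@H](C)CC(=O)OC[C@H](O)COC(C)=O)[C@]2(C)CCCC(C)(C)[C@@H]2CC1 | intermediate
27 | ozone | [O-][O+]=O | starting material
28 | secondary ozonide of 26 (1,2,4-trioxolane spanning the two former alkene carbons; configuration at these two carbons undefined) | CC1(OOC3(CC[C@@H](C)CC(=O)OC[C@H](O)COC(C)=O)O1)CC[C@H]2C(C)(C)CCC[C@]23C | intermediate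
29 | (2R)-3-(acetyloxy)-2-hydroxypropyl (3R)-3-methyl-6-oxo-6-[(1R,2S)-1,3,3-trimethyl-2-(3-oxobutyl)cyclohexyl]hexanoate | CC(=O)CC[C@H]1C(C)(C)CCC[C@@]1(C)C(=O)CC[C@@H](C)CC(=O)OC[C@H](O)COC(C)=O | target

## Step count and risks

Total step count: 13. Longest linear sequence: 11 steps (1 → 29 through steps 1–5 and 8–13); steps 6 and 7 make the side-chain fragment.

Steps most likely to fail:

1. Step 4 (new method). Hydrogen atom transfer may outpace nickel capture, so that the tertiary radical is simply reduced; the C–I bond may be reduced, the enone may undergo conjugate reduction, or the nickel-derived primary radical may add 7-endo to the isopropenyl group. The fallback uses known chemistry only, sets out from 1 and comes back at 10. The lithium dienolate of 1 is alkylated with (Z)-3-bromo-1-iodoprop-1-ene (LiN(i-Pr)2, THF, −78 °C) to give (5R,6RS)-6-[(2Z)-3-iodoprop-2-en-1-yl]-2-methyl-5-(prop-1-en-2-yl)cyclohex-2-en-1-one F1. Methylation as in step 2 (LiN(i-Pr)2, MeI) should give (5S,6R)-6-[(2Z)-3-iodoprop-2-en-1-yl]-2,6-dimethyl-5-(prop-1-en-2-yl)cyclohex-2-en-1-one F2. A reductive Mizoroki–Heck cyclisation (Pd(OAc)2, PPh3, HCO2Na, Et4NCl, DMF, 80 °C) should then close the same bond: 6-exo-trig carbopalladation of the isopropenyl group by the alkenylpalladium, then formate reduction of the neopentyl-type alkylpalladium that has no β-hydrogen. This gives (4aS,8aR)-2,5,5,8a-tetramethyl-4a,5,8,8a-tetrahydronaphthalen-1(4H)-one F3. Hydrogenation of its isolated cis-disubstituted alkene over RhCl(PPh3)3 (H2, benzene), which spares the trisubstituted enone, returns to 10.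

2. Step 8. Oxidative addition and transmetalation may be slow at the enol triflate flanked by a quaternary carbon and a methyl group, so that protodezincation, β-hydride elimination or S–O cleavage back to the ketone take over. The fallback replaces the cross-coupling by a carbonyl addition, sets out from 10 and 17 and comes back at 21. Iodo ester 17 is reduced (i-Bu2AlH, CH2Cl2, −78 → 0 °C) to (3S)-5-iodo-3-methylpentan-1-ol F4 and silylated (t-BuMe2SiCl, imidazole, CH2Cl2) to tert-butyl{[(3S)-5-iodo-3-methylpentyl]oxy}dimethylsilane F5. Iodine–lithium exchange (t-BuLi, Et2O, −78 °C), transmetalation with anhydrous CeCl3 and 1,2-addition to enone 10 should give the tertiary allylic alcohol (4aS,8aR)-1-[(3R)-5-{[tert-butyl(dimethyl)silyl]oxy}-3-methylpentyl]-2,5,5,8a-tetramethyl-1,4,4a,5,6,7,8,8a-octahydronaphthalen-1-ol F6 (C-1 configuration of no consequence). Ionic hydrogenation (Et3SiH, CF3CO2H, CH2Cl2, −20 °C; then K2CO3, MeOH) should deliver hydride to the unhindered end of the allyl cation, move the double bond into the tetrasubstituted position and free the primary alcohol, giving (3R)-3-methyl-5-[(4aS,8aR)-2,5,5,8a-tetramethyl-3,4,4a,5,6,7,8,8a-octahydronaphthalen-1-yl]pentan-1-ol F7. Oxidation (TEMPO, PhI(OAc)2, MeCN/H2O) leads to acid 21.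

3. Step 13. The hindered tetrasubstituted alkene may take up one oxygen only (epoxidation) or give an ozonide that resists reduction, and the longer handling may cause acyl migration in the monoacetylated glyceride. The fallback moves the cleavage ahead of the glyceride and changes the oxidant, sets out from 21 and comes back at 29. Acid 21 is cleaved with RuO4 made in the flask (RuCl3·xH2O cat., NaIO4, CCl4/MeCN/H2O) to (3R)-3-methyl-6-oxo-6-[(1R,2S)-1,3,3-trimethyl-2-(3-oxobutyl)cyclohexyl]hexanoic acid F8. Steglich esterification with 22 (DCC, DMAP, CH2Cl2) gives [(4R)-2,2-dimethyl-1,3-dioxolan-4-yl]methyl (3R)-3-methyl-6-oxo-6-[(1R,2S)-1,3,3-trimethyl-2-(3-oxobutyl)cyclohexyl]hexanoate F9. Acetal cleavage (AcOH/H2O, 40 °C) gives (2R)-2,3-dihydroxypropyl (3R)-3-methyl-6-oxo-6-[(1R,2S)-1,3,3-trimethyl-2-(3-oxobutyl)cyclohexyl]hexanoate F10, and primary acetylation as in step 12 (AcCl, 2,4,6-collidine, −78 °C) gives 29.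

Further compounds
F1 | step 4 | (5R,6RS)-6-[(2Z)-3-iodoprop-2-en-1-yl]-2-methyl-5-(prop-1-en-2-yl)cyclohex-2-en-1-one | CC1=CC[C@@H](C(C)=C)C(C/C=C\I)C1=O
F2 | step 4 | (5S,6R)-6-[(2Z)-3-iodoprop-2-en-1-yl]-2,6-dimethyl-5-(prop-1-en-2-yl)cyclohex-2-en-1-one | CC1=CC[C@@H](C(C)=C)[C@@](C)(C/C=C\I)C1=O
F3 | step 4 | (4aS,8aR)-2,5,5,8a-tetramethyl-4a,5,8,8a-tetrahydronaphthalen-1(4H)-one | CC1=CC[C@H]2C(C)(C)C=CC[C@@]2(C)C1=O
F4 | step 8 | (3S)-5-iodo-3-methylpentan-1-ol | ICC[C@@H](C)CCO
F5 | step 8 | tert-butyl{[(3S)-5-iodo-3-methylpentyl]oxy}dimethylsilane | ICC[C@@H](C)CCO[Si](C)(C)C(C)(C)C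
F6 | step 8 | (4aS,8aR)-1-[(3R)-5-{[tert-butyl(dimethyl)silyl]oxy}-3-methylpentyl]-2,5,5,8a-tetramethyl-1,4,4a,5,6,7,8,8a-octahydronaphthalen-1-ol | CC1=CC[C@H]2C(C)(C)CCC[C@@]2(C)C1(O)CC[C@@H](C)CCO[Si](C)(C)C(C)(C)C
F7 | step 8 | (3R)-3-methyl-5-[(4aS,8aR)-2,5,5,8a-tetramethyl-3,4,4a,5,6,7,8,8a-octahydronaphthalen-1-yl]pentan-1-ol | CC1=C(CC[C@@H](C)CCO)[C@]2(C)CCCC(C)(C)[C@@H]2CC1
F8 | step 13 | (3R)-3-methyl-6-oxo-6-[(1R,2S)-1,3,3-trimethyl-2-(3-oxobutyl)cyclohexyl]hexanoic acid | CC(=O)CC[C@H]1C(C)(C)CCC[C@@]1(C)C(=O)CC[C@@H](C)CC(=O)O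
F9 | step 13 | [(4R)-2,2-dimethyl-1,3-dioxolan-4-yl]methyl (3R)-3-methyl-6-oxo-6-[(1R,2S)-1,3,3-trimethyl-2-(3-oxobutyl)cyclohexyl]hexanoate | CC(=O)CC[C@H]1C(C)(C)CCC[C@@]1(C)C(=O)CC[C@@H](C)CC(=O)OC[C@H]2COC(C)(C)O2
F10 | step 13 | (2R)-2,3-dihydroxypropyl (3R)-3-methyl-6-oxo-6-[(1R,2S)-1,3,3-trimethyl-2-(3-oxobutyl)cyclohexyl]hexanoate | CC(=O)CC[C@H]1C(C)(C)CCC[C@@]1(C)C(=O)CC[C@@H](C)CC(=O)OC[C@H](O)CO
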